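**Plan**

- Cuts, in retrosynthetic order: the hydroquinone/quinone redox pair; the prenyl C=C bond (cross-metathesis); the bond between furan C2 and benzene C1' (C–H/quinone union); the ester C(=O)–O bond; the carbinol C–CH2(allyl) bond.
- Forward: furan-3-carbaldehyde is allylated, the carbinol is esterified with senecioic acid, benzoquinone is joined to the free furan α-carbon, metathesis turns the allyl into the prenyl chain, and reduction gives the hydroquinone. No ring is formed; both rings are bought intact.
- Feature that makes the key step possible: the 2,5-dihydroxyphenyl ring is a p-benzoquinone at the reduced level, bonded through C1' to furan α-carbon C2. In the precursor this carbon (C5 of the 3-substituted furan) bears H and is the unhindered nucleophilic α-position, while oxidation to the quinone makes the other, normally nucleophilic, ring carbon electrophilic (polarity reversal).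
- Stereochemistry: the single (S) centre comes from catalyst-controlled Si-face allylboration in step 1 and is carried through unchanged (acyl transfer at the carboxyl carbon; later steps act elsewhere).
- No protecting groups: the quinone masks the hydroquinone through the metathesis, and the acid-sensitive prenyl alkene is made only after the Lewis acid step.

Key step: step 3

Remark: CIP analysis of the target SMILES gives (S) at the carbinol carbon (O > furan C4 > CH2 > H); all intermediates are named on that basis.

**Route**

Step 1
Reactants: 1 furan-3-carbaldehyde; 2 allylboronic acid pinacol ester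
Product: 4 (S)-1-(furan-3-yl)but-3-en-1-ol, via homoallyl pinacol borate 3 (not isolated)
Conditions: 2 (1.2 equiv), (S)-TRIP [(S)-3,3'-bis(2,4,6-triisopropylphenyl)-BINOL hydrogen phosphate] (5 mol %), toluene, −30 °C; then aq NaHCO3
Reagents that add atoms: allylboronic acid pinacol ester, C=CCB1OC(C)(C)C(C)(C)O1
Why: Chiral phosphoric acid-catalysed allylboration through a closed chair transition state, in which the (S)-catalyst (the antipode of the one that gives (R)-carbinols from aryl aldehydes) is expected to direct allyl transfer to the Si face of the aldehyde and so set the (S)-carbinol; the borate 3 is hydrolysed on work-up.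

Step 2
Reactants: 4 (S)-1-(furan-3-yl)but-3-en-1-ol; 5 3-methylbut-2-enoic acid (senecioic acid)
Product: 6 (S)-1-(furan-3-yl)but-3-en-1-yl 3-methylbut-2-enoate
Conditions: 5 (1.5 equiv), DCC (1.5 equiv), DMAP (10 mol %), CH2Cl2, 0 °C to rt
Reagents that add atoms: 3-methylbut-2-enoic acid, CC(C)=CC(=O)O
Why: Steglich esterification transfers the senecioyl group to the carbinol oxygen without breaking the C–O bond at the stereocentre, so the (S) configuration is retained, and catalytic DMAP at 0 °C should keep the shift of the double bond out of conjugation low.

Step 3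
Reactants: 6 (S)-1-(furan-3-yl)but-3-en-1-yl 3-methylbut-2-enoate; 7 1,4-benzoquinone
Product: 9 (S)-1-[5-(3,6-dioxocyclohexa-1,4-dien-1-yl)furan-3-yl]but-3-en-1-yl 3-methylbut-2-enoate, via hydroquinone adduct 8 (not isolated)
Conditions: 7 (2.5 equiv), Sc(OTf)3 (10 mol %), MeCN, −20 to 0 °C, Ar, dark
Reagents that add atoms: 1,4-benzoquinone, O=C1C=CC(=O)C=C1
Why: Scandium-bound benzoquinone is attacked at a ring CH by furan C5 (Friedel–Crafts-type conjugate addition), loss of the furan proton and tautomerisation give hydroquinone 8, and 8, which is more easily oxidised than hydroquinone itself, passes two hydrogens to a second benzoquinone to give quinone 9. The closest known reaction type is the acid-catalysed substituting addition of furans, pyrroles and indoles to p-quinones, which with excess quinone ends at the heteroaryl quinone. No ring is closed and no stereocentre is formed; the carbinol centre is not involved as long as the furylic ester does not ionise, which the catalytic Lewis acid at or below 0 °C is meant to ensure. The step needs C5 over C2 of the furan: C2 is flanked by the branched 1-acyloxybutenyl group at C3, whose acyloxy group also cancels the activation a 3-alkyl group gives to C2, so the free remote α-position should react. It also needs mono-arylation and attack by the furan, not the alkene: oxidation to 9 turns the new aryl group into an acceptor that deactivates the furan towards a second quinone, and the side chain still ends in a monosubstituted alkene, far less nucleophilic than a prenyl group, which is why the metathesis comes after this step.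

Step 4
Reactants: 9 (S)-1-[5-(3,6-dioxocyclohexa-1,4-dien-1-yl)furan-3-yl]but-3-en-1-yl 3-methylbut-2-enoate; 10 2-methylbut-2-ene
Product: 11 (S)-1-[5-(3,6-dioxocyclohexa-1,4-dien-1-yl)furan-3-yl]-4-methylpent-3-en-1-yl 3-methylbut-2-enoate
Conditions: Hoveyda–Grubbs II (5 mol %), 10 (large excess, co-solvent), CH2Cl2, 35 °C
Reagents that add atoms: 2-methylbut-2-ene, CC=C(C)C
Why: Olefin cross-metathesis of the monosubstituted alkene with a large excess of 2-methylbut-2-ene should give the trisubstituted prenyl alkene with loss of propene, the β,β-disubstituted enoate and the quinone double bonds being electron-poor spectator olefins and the phosphine-free catalyst leaving the quinone untouched; the stereocentre is remote.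

Step 5
Reactants: 11 (S)-1-[5-(3,6-dioxocyclohexa-1,4-dien-1-yl)furan-3-yl]-4-methylpent-3-en-1-yl 3-methylbut-2-enoate
Product: 12 (S)-1-[5-(2,5-dihydroxyphenyl)furan-3-yl]-4-methylpent-3-en-1-yl 3-methylbut-2-enoate (target)
Conditions: Na2S2O4 (3 equiv), EtOAc/aq phosphate buffer pH 7, rt, Ar
Reagents that add atoms: none
Why: Dithionite reduction of the quinone to the hydroquinone by two-electron, two-proton transfer at near-neutral pH, conditions under which the enoate, the prenyl alkene and the furylic ester should be inert and the stereocentre is not touched.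

**Compound list**

1 | furan-3-carbaldehyde | O=Cc1ccoc1 | starting material
2 | allylboronic acid pinacol ester (2-allyl-4,4,5,5-tetramethyl-1,3,2-dioxaborolane) | C=CCB1OC(C)(C)C(C)(C)O1 | starting material
3 | (S)-2-{[1-(furan-3-yl)but-3-en-1-yl]oxy}-4,4,5,5-tetramethyl-1,3,2-dioxaborolane | C=CC[C@H](OB1OC(C)(C)C(C)(C)O1)c1ccoc1 | intermediate
4 | (S)-1-(furan-3-yl)but-3-en-1-ol | C=CC[C@H](O)c1ccoc1 | intermediate
5 | 3-methylbut-2-enoic acid (senecioic acid) | CC(C)=CC(=O)O | starting material
6 | (S)-1-(furan-3-yl)but-3-en-1-yl 3-methylbut-2-enoate | C=CC[C@H](OC(=O)C=C(C)C)c1ccoc1 | intermediate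
7 | 1,4-benzoquinone | O=C1C=CC(=O)C=C1 | starting material
8 | (S)-1-[5-(2,5-dihydroxyphenyl)furan-3-yl]but-3-en-1-yl 3-methylbut-2-enoate | C=CC[C@H](OC(=O)C=C(C)C)c1coc(-c2cc(O)ccc2O)c1 | intermediate
9 | (S)-1-[5-(3,6-dioxocyclohexa-1,4-dien-1-yl)furan-3-yl]but-3-en-1-yl 3-methylbut-2-enoate | C=CC[C@H](OC(=O)C=C(C)C)c1coc(C2=CC(=O)C=CC2=O)c1 | intermediate
10 | 2-methylbut-2-ene | CC=C(C)C | starting material
11 | (S)-1-[5-(3,6-dioxocyclohexa-1,4-dien-1-yl)furan-3-yl]-4-methylpent-3-en-1-yl 3-methylbut-2-enoate | CC(C)=CC[C@H](OC(=O)C=C(C)C)c1coc(C2=CC(=O)C=CC2=O)c1 | intermediate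
12 | (S)-1-[5-(2,5-dihydroxyphenyl)furan-3-yl]-4-methylpent-3-en-1-yl 3-methylbut-2-enoate | CC(C)=CC[C@H](OC(=O)C=C(C)C)c1coc(-c2cc(O)ccc2O)c1 | target

**Step count and risks**

Total step count: 5. Longest linear sequence: 5 steps (from furan-3-carbaldehyde).

Steps most likely to fail:

1. Step 3. The quinone may attack the α-carbon next to the side chain instead of the remote one. The Lewis acid may ionise the furylic ester, with elimination or loss of configuration. An α-unsubstituted furan may also react too slowly. The fallback sets out from 6 and comes back at 9. Iridium-catalysed C–H borylation ([Ir(OMe)(cod)]2, dtbpy, B2pin2 as limiting boron source, hexane, rt) is sterically controlled and much faster at a furan α-C–H than at the monosubstituted alkene. It should give (S)-1-[5-(4,4,5,5-tetramethyl-1,3,2-dioxaborolan-2-yl)furan-3-yl]but-3-en-1-yl 3-methylbut-2-enoate F1. Suzuki–Miyaura coupling of the boronate with 2-bromo-1,4-bis(tert-butyldimethylsilyloxy)benzene (XPhos Pd G3, aq K3PO4, THF, rt to 40 °C) should give (S)-1-{5-[2,5-bis(tert-butyldimethylsilyloxy)phenyl]furan-3-yl}but-3-en-1-yl 3-methylbut-2-enoate F2. Et3N·3HF in THF should free hydroquinone 8, and Ag2O in Et2O should oxidise 8 to quinone 9, where the route is rejoined.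

2. Step 4. The ruthenium alkylidene may cyclise onto the senecioate double bond (ring-closing metathesis with loss of isobutene), or the quinone may stall the catalyst. The fallback sets out from 4 and comes back at 11. Cross-metathesis of the free alcohol 4 with 2-methylbut-2-ene (Grubbs II, CH2Cl2), where neither enoate nor quinone is present, should give (S)-1-(furan-3-yl)-4-methylpent-3-en-1-ol F3. Steglich esterification as in step 2 should give (S)-1-(furan-3-yl)-4-methylpent-3-en-1-yl 3-methylbut-2-enoate F4. The quinone coupling under the conditions of step 3 should then pass through the hydroquinone level (12 itself) to quinone 11, where the route is rejoined. The prenyl alkene would then have to survive the Lewis acid step.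

3. Step 1. Facial selectivity may be insufficient with the small heteroaryl aldehyde, and the sense of induction is assigned by analogy. The fallback sets out from 1 and comes back at 4. Allylmagnesium bromide in Et2O at −78 °C should give racemic 1-(furan-3-yl)but-3-en-1-ol F5. Lipase-catalysed kinetic resolution (Burkholderia cepacia lipase, vinyl acetate, MTBE, 30 °C) is expected, by Kazlauskas' rule, to acetylate the (R)-enantiomer to (R)-1-(furan-3-yl)but-3-en-1-yl acetate F6 and leave (S)-alcohol 4. Chromatography separates 4, which re-enters the route at step 2.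

**Further compounds**

F1 | step 3 | (S)-1-[5-(4,4,5,5-tetramethyl-1,3,2-dioxaborolan-2-yl)furan-3-yl]but-3-en-1-yl 3-methylbut-2-enoate | C=CC[C@H](OC(=O)C=C(C)C)c1coc(B2OC(C)(C)C(C)(C)O2)c1
F2 | step 3 | (S)-1-{5-[2,5-bis(tert-butyldimethylsilyloxy)phenyl]furan-3-yl}but-3-en-1-yl 3-methylbut-2-enoate | C=CC[C@H](OC(=O)C=C(C)C)c1coc(-c2cc(O[Si](C)(C)C(C)(C)C)ccc2O[Si](C)(C)C(C)(C)C)c1
F3 | step 4 | (S)-1-(furan-3-yl)-4-methylpent-3-en-1-ol | CC(C)=CC[C@H](O)c1ccoc1
F4 | step 4 | (S)-1-(furan-3-yl)-4-methylpent-3-en-1-yl 3-methylbut-2-enoate | CC(C)=CC[C@H](OC(=O)C=C(C)C)c1ccoc1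
F5 | step 1 | rac-1-(furan-3-yl)but-3-en-1-ol | C=CCC(O)c1ccoc1
F6 | step 1 | (R)-1-(furan-3-yl)but-3-en-1-yl acetate | C=CC[C@@H](OC(C)=O)c1ccoc1
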